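**Retrosynthetic overview**
- Target ⇐ its hexasilyl ether; the E‑styryl arm is attached last by Mizoroki–Heck coupling to a 6‑bromo cis‑2,3‑diaryl‑1,4‑benzodioxane (no ring formed).
- cis‑Benzodioxane ⇐ 3‑aryl‑1,4‑benzodioxin‑2‑one: the catechol‑type aryl is added to the lactone carbonyl as an organocerium, then the hemiketal is reduced with hydride anti to the existing aryl (second stereocentre by 1,2‑relay; the lactone ring becomes the dioxane ring).
- Lactone ⇐ 4‑bromo‑o‑benzoquinone (oxidative dearomatisation of 4‑bromocatechol) + aryl ketene enolate, catalytic asymmetric [4+2]: the only ring‑forming step and the first stereocentre.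
- All four arene rings are bought (catechol supplies ring A and the catechol‑type aryl); only the dioxane ring is built.

Abbreviations: TBS = tert‑butyldimethylsilyl; TBSO = tert‑butyldimethylsilyloxy.
Assumption: O‑benzoylquinine gives the (S)‑configured lactone in the key step (by analogy with its sense of induction in related ketene‑enolate reactions); if the sense is opposite, the pseudo‑enantiomeric O‑benzoylquinidine is used with no other change.

Step 1
Reactants: 1 catechol (benzene‑1,2‑diol)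
Product: 2 4‑bromocatechol (4‑bromobenzene‑1,2‑diol)
Conditions: NBS (1.0 equiv), HBF4·OEt2 (cat.), MeCN, −30 °C to rt
Reagents that add atoms: N‑bromosuccinimide, O=C1CCC(=O)N1Br
Why: Electrophilic aromatic bromination goes to the position para to one hydroxyl and meta to the other, the most activated and least hindered site, so acid‑promoted NBS gives the 4‑bromo isomer.

Step 2
Reactants: 2 4‑bromocatechol
Product: 3 4‑bromo‑1,2‑bis(TBSO)benzene
Conditions: TBSCl (2.3 equiv), imidazole, DMF, rt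
Reagents that add atoms: tert‑butyldimethylsilyl chloride, CC(C)(C)[Si](C)(C)Cl
Why: Imidazole‑promoted O‑silylation masks both phenols so that the aryl bromide can later be turned into an aryl nucleophile.

Step 3
Reactants: 4 3,5‑dihydroxyphenylacetic acid
Product: 5 tert‑butyldimethylsilyl 2‑[3,5‑bis(TBSO)phenyl]acetate
Conditions: TBSCl (3.4 equiv), imidazole, DMF, rt
Reagents that add atoms: tert‑butyldimethylsilyl chloride, CC(C)(C)[Si](C)(C)Cl
Why: Exhaustive silylation gives the two aryl silyl ethers and the silyl ester, which is the direct precursor of the acid chloride under neutral conditions.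

Step 4
Reactants: 5 tert‑butyldimethylsilyl 2‑[3,5‑bis(TBSO)phenyl]acetate
Product: 6 2‑[3,5‑bis(TBSO)phenyl]acetyl chloride
Conditions: (COCl)2, DMF (cat.), CH2Cl2, 0 °C to rt
Reagents that add atoms: oxalyl chloride, ClC(=O)C(=O)Cl
Why: Chloroiminium (Vilsmeier‑type) activation converts the silyl ester directly into the acid chloride without free HCl, so the aryl silyl ethers survive.

Step 5
Reactants: 2 4‑bromocatechol; 6 2‑[3,5‑bis(TBSO)phenyl]acetyl chloride
Product: 9 (3S)‑7‑bromo‑3‑[3,5‑bis(TBSO)phenyl]‑1,4‑benzodioxin‑2(3H)‑one, via bromoquinone 7 (not isolated), via arylketene 8 (not isolated)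
Conditions: 2, Ag2O (2.5 equiv), Na2SO4, THF, 0 °C, dark, cold filtration under argon; then 6 (1.1 equiv), O‑benzoylquinine (10 mol%), i‑Pr2NEt (1.1 equiv, added over 4 h), THF, −78 °C
Reagents that add atoms: none
Why: Proposed new method: Ag2O oxidation breaks the aromaticity of 2 to give the electrophilic o‑quinone heterodiene 7; the chiral ammonium enolate formed from ketene 8 and O‑benzoylquinine adds through its unshielded face with its carbon to the quinone oxygen para to bromine (the other carbonyl is deactivated as a vinylogous acyl bromide, and this attack leaves the better‑stabilised aryloxide meta to bromine, pKa about 9.0 for 3‑bromophenol against 9.4 for 4‑bromophenol), and that aryloxide then acylates and releases the catalyst, so the stereocentre is set under catalyst control in a formal inverse‑demand hetero‑Diels–Alder [4+2] that restores the arene; the closest known reaction is the cinchona‑alkaloid‑catalysed [4+2] of arylacetyl‑chloride‑derived ketene enolates with o‑chloranil (90–99% ee), and the untested elements are a mono‑halogenated, unblocked quinone and its regiochemistry, for which only a modest preference (roughly 4:1, minor isomer removed by chromatography) is expected.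

Step 6
Reactants: 3 4‑bromo‑1,2‑bis(TBSO)benzene; 9 (3S)‑7‑bromo‑3‑[3,5‑bis(TBSO)phenyl]‑1,4‑benzodioxin‑2(3H)‑one
Product: 13 (2S,3R)‑6‑bromo‑3‑[3,4‑bis(TBSO)phenyl]‑2‑[3,5‑bis(TBSO)phenyl]‑2,3‑dihydro‑1,4‑benzodioxine (aryl groups cis), via aryllithium 10 (not isolated), via arylcerium dichloride 11 (not isolated), via hemiketal 12 (not isolated)
Conditions: 3, n‑BuLi, THF, −78 °C; CeCl3 (anhydrous), −78 °C; 9, −78 °C; AcOH; then Et3SiH (3 equiv), BF3·OEt2 (4 equiv), CH2Cl2, −78 to −30 °C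
Reagents that add atoms: none
Why: Reductive arylation of a lactone as in C‑aryl glycoside synthesis: the weakly basic organocerium adds once to the aryl‑ester carbonyl without enolising the acidic neighbouring C–H or touching the ring bromide, BF3 then ionises the hemiketal to a 2‑aryl oxocarbenium ion in which the neighbouring 3,5‑disilyloxyphenyl group sits pseudoaxial to avoid allylic strain, and Et3SiH delivers hydride anti to it, so the new C–H is trans to that aryl group and the two aryl groups end up cis (new centre R by 1,2‑induction).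

Step 7
Reactants: 14 3,5‑dihydroxybenzaldehyde
Product: 15 3,5‑bis(TBSO)benzaldehyde
Conditions: TBSCl (2.3 equiv), imidazole, DMF, rt
Reagents that add atoms: tert‑butyldimethylsilyl chloride, CC(C)(C)[Si](C)(C)Cl
Why: Imidazole‑promoted O‑silylation protects both phenols ahead of the ylide and palladium steps.

Step 8
Reactants: 15 3,5‑bis(TBSO)benzaldehyde
Product: 16 3,5‑bis(TBSO)styrene (1‑ethenyl‑3,5‑bis(TBSO)benzene)
Conditions: Ph3PCH3Br, KN(SiMe3)2, THF, 0 °C; then 15, 0 °C to rt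
Reagents that add atoms: methyltriphenylphosphonium bromide, C[P+](c1ccccc1)(c1ccccc1)c1ccccc1.[Br-]
Why: Wittig methylenation with the pre‑formed non‑stabilised ylide converts the aldehyde into the terminal alkene without free alkoxide, so the aryl silyl ethers survive.

Step 9
Reactants: 13 (2S,3R)‑6‑bromo‑3‑[3,4‑bis(TBSO)phenyl]‑2‑[3,5‑bis(TBSO)phenyl]‑2,3‑dihydro‑1,4‑benzodioxine; 16 3,5‑bis(TBSO)styrene
Product: 17 (2S,3R)‑3‑[3,4‑bis(TBSO)phenyl]‑2‑[3,5‑bis(TBSO)phenyl]‑6‑[(E)‑2‑[3,5‑bis(TBSO)phenyl]ethenyl]‑2,3‑dihydro‑1,4‑benzodioxine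
Conditions: Pd(P(t‑Bu)3)2 (3 mol%), Cy2NMe (1.2 equiv), 1,4‑dioxane, 60 °C
Reagents that add atoms: none
Why: Mizoroki–Heck reaction: the electron‑rich aryl bromide adds oxidatively to the bulky zerovalent palladium catalyst, syn‑carbopalladation at the terminal alkene carbon and syn β‑hydride elimination give the E‑stilbene, and the mild amine base leaves the silyl ethers and both benzylic stereocentres untouched.

Step 10
Reactants: 17 hexasilyl ether of the target
Product: 18 5‑[(E)‑2‑[(2S,3R)‑3‑(3,4‑dihydroxyphenyl)‑2‑(3,5‑dihydroxyphenyl)‑2,3‑dihydro‑1,4‑benzodioxin‑6‑yl]ethenyl]benzene‑1,3‑diol (CNP0283264.2; aryl groups cis)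
Conditions: Bu4NF (7 equiv), AcOH (7 equiv), THF, 0 °C to rt, argon
Reagents that add atoms: none
Why: Fluoride‑mediated desilylation buffered with acetic acid frees the six phenols without generating a phenoxide that could open the benzylic aryl ether through a quinone methide, so the cis stereocentres are retained.

**Compound list**
1 | catechol (benzene‑1,2‑diol) | Oc1ccccc1O | starting material
2 | 4‑bromocatechol | Oc1ccc(Br)cc1O | intermediate
3 | 4‑bromo‑1,2‑bis(TBSO)benzene | CC(C)(C)[Si](C)(C)Oc1ccc(Br)cc1O[Si](C)(C)C(C)(C)C | intermediate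
4 | 3,5‑dihydroxyphenylacetic acid | OC(=O)Cc1cc(O)cc(O)c1 | starting material
5 | tert‑butyldimethylsilyl 2‑[3,5‑bis(TBSO)phenyl]acetate | CC(C)(C)[Si](C)(C)OC(=O)Cc1cc(O[Si](C)(C)C(C)(C)C)cc(O[Si](C)(C)C(C)(C)C)c1 | intermediate
6 | 2‑[3,5‑bis(TBSO)phenyl]acetyl chloride | ClC(=O)Cc1cc(O[Si](C)(C)C(C)(C)C)cc(O[Si](C)(C)C(C)(C)C)c1 | intermediate
7 | 4‑bromo‑1,2‑benzoquinone (4‑bromocyclohexa‑3,5‑diene‑1,2‑dione) | O=C1C=CC(Br)=CC1=O | intermediate
8 | [3,5‑bis(TBSO)phenyl]ketene | O=C=Cc1cc(O[Si](C)(C)C(C)(C)C)cc(O[Si](C)(C)C(C)(C)C)c1 | intermediate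
9 | (3S)‑7‑bromo‑3‑[3,5‑bis(TBSO)phenyl]‑1,4‑benzodioxin‑2(3H)‑one | O=C1Oc2cc(Br)ccc2O[C@H]1c1cc(O[Si](C)(C)C(C)(C)C)cc(O[Si](C)(C)C(C)(C)C)c1 | intermediate
10 | [3,4‑bis(TBSO)phenyl]lithium | [Li]c1ccc(O[Si](C)(C)C(C)(C)C)c(O[Si](C)(C)C(C)(C)C)c1 | intermediate
11 | dichloro[3,4‑bis(TBSO)phenyl]cerium | Cl[Ce](Cl)c1ccc(O[Si](C)(C)C(C)(C)C)c(O[Si](C)(C)C(C)(C)C)c1 | intermediate
12 | (3S)‑7‑bromo‑2‑[3,4‑bis(TBSO)phenyl]‑3‑[3,5‑bis(TBSO)phenyl]‑2,3‑dihydro‑1,4‑benzodioxin‑2‑ol (both epimers at C2; in equilibrium with the open keto‑phenol) | OC1(c2ccc(O[Si](C)(C)C(C)(C)C)c(O[Si](C)(C)C(C)(C)C)c2)Oc2cc(Br)ccc2O[C@H]1c1cc(O[Si](C)(C)C(C)(C)C)cc(O[Si](C)(C)C(C)(C)C)c1 | intermediate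
13 | (2S,3R)‑6‑bromo‑3‑[3,4‑bis(TBSO)phenyl]‑2‑[3,5‑bis(TBSO)phenyl]‑2,3‑dihydro‑1,4‑benzodioxine | Brc1ccc2c(c1)O[C@H](c1ccc(O[Si](C)(C)C(C)(C)C)c(O[Si](C)(C)C(C)(C)C)c1)[C@H](c1cc(O[Si](C)(C)C(C)(C)C)cc(O[Si](C)(C)C(C)(C)C)c1)O2 | intermediate
14 | 3,5‑dihydroxybenzaldehyde | O=Cc1cc(O)cc(O)c1 | starting material
15 | 3,5‑bis(TBSO)benzaldehyde | O=Cc1cc(O[Si](C)(C)C(C)(C)C)cc(O[Si](C)(C)C(C)(C)C)c1 | intermediate
16 | 3,5‑bis(TBSO)styrene | C=Cc1cc(O[Si](C)(C)C(C)(C)C)cc(O[Si](C)(C)C(C)(C)C)c1 | intermediate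
17 | (2S,3R)‑3‑[3,4‑bis(TBSO)phenyl]‑2‑[3,5‑bis(TBSO)phenyl]‑6‑[(E)‑2‑[3,5‑bis(TBSO)phenyl]ethenyl]‑2,3‑dihydro‑1,4‑benzodioxine | CC(C)(C)[Si](C)(C)Oc1cc(O[Si](C)(C)C(C)(C)C)cc(/C=C/c2ccc3c(c2)O[C@H](c2ccc(O[Si](C)(C)C(C)(C)C)c(O[Si](C)(C)C(C)(C)C)c2)[C@H](c2cc(O[Si](C)(C)C(C)(C)C)cc(O[Si](C)(C)C(C)(C)C)c2)O3)c1 | intermediate
18 | 5‑[(E)‑2‑[(2S,3R)‑3‑(3,4‑dihydroxyphenyl)‑2‑(3,5‑dihydroxyphenyl)‑2,3‑dihydro‑1,4‑benzodioxin‑6‑yl]ethenyl]benzene‑1,3‑diol | Oc1cc(O)cc(/C=C/c2ccc3c(c2)O[C@H](c2ccc(O)c(O)c2)[C@H](c2cc(O)cc(O)c2)O3)c1 | target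

**Totals**
Total step count: 10. Longest linear sequence: 6 steps (steps 3, 4, 5, 6, 9, 10; 4 → 5 → 6 → 9 → 13 → 17 → 18).

**Three steps most likely to fail**

Step 5. The unblocked mono‑bromo quinone may be attacked at ring carbon instead of oxygen, the regiochemical preference may be small, and the level and sense of induction are untested on this quinone. The fallback builds lactone 9 by carbene O–H insertion instead of a quinone cycloaddition; it sets out from 6 and returns at 9. Methanolysis of 6 (MeOH, pyridine) gives methyl 2‑[3,5‑bis(TBSO)phenyl]acetate F1. Diazo transfer (4‑acetamidobenzenesulfonyl azide, DBU, MeCN) gives methyl 2‑diazo‑2‑[3,5‑bis(TBSO)phenyl]acetate F2. Enantioselective insertion into the O–H bond of commercial 5‑bromo‑2‑hydroxybenzaldehyde (Pd(PhCN)2Cl2, a chiral spiro‑bis(oxazoline) ligand, NaB[3,5‑(CF3)2C6H3]4, CHCl3, rt) gives methyl (2S)‑2‑(4‑bromo‑2‑formylphenoxy)‑2‑[3,5‑bis(TBSO)phenyl]acetate F3, with the regiochemistry fixed by the phenol used. Baeyer–Villiger oxidation (mCPBA, CH2Cl2) gives methyl (2S)‑2‑[4‑bromo‑2‑(formyloxy)phenoxy]‑2‑[3,5‑bis(TBSO)phenyl]acetate F4. Acidic methanolysis (TsOH, MeOH) frees methyl (2S)‑2‑(4‑bromo‑2‑hydroxyphenoxy)‑2‑[3,5‑bis(TBSO)phenyl]acetate F5, which lactonises (TsOH, toluene, 80 °C) to 9.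

Step 6. The lactone may enolise and racemise, the aryl nucleophile may add twice after ring opening, the oxocarbenium ion may eliminate to the benzodioxin, or open‑chain ketone reduction may erode the cis selectivity. The fallback replaces substrate‑controlled hydride delivery by a stereoconvergent reduction and an invertive ring closure; it sets out from 12 (isolated by aqueous work‑up after the organocerium addition) and returns at 13. The open keto‑phenol tautomer of 12, whose α‑centre epimerises freely, undergoes asymmetric transfer hydrogenation with dynamic kinetic resolution (RuCl[(R,R)‑TsDPEN](p‑cymene), HCO2H/Et3N, DMF, 40 °C) to give (1S,2S)‑2‑(4‑bromo‑2‑hydroxyphenoxy)‑1‑[3,4‑bis(TBSO)phenyl]‑2‑[3,5‑bis(TBSO)phenyl]ethan‑1‑ol F6, the like (threo) isomer expected by analogy with benzoin. Intramolecular Mitsunobu etherification (PPh3, DIAD, THF, 0 °C) closes the dioxane ring with inversion at the carbinol carbon and gives cis‑13.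

Step 9. The hindered, electron‑rich bromide may couple sluggishly or give some 1,1‑diaryl alkene or Z isomer. The fallback fixes the alkene geometry before the coupling; it sets out from 15 (coupled with 13) and returns at 17. Boron–Wittig olefination of 15 (CH2(Bpin)2, lithium 2,2,6,6‑tetramethylpiperidide, THF, −78 °C to rt) gives 2‑[(E)‑2‑[3,5‑bis(TBSO)phenyl]ethenyl]‑4,4,5,5‑tetramethyl‑1,3,2‑dioxaborolane F7. Suzuki–Miyaura coupling of F7 with 13 (Pd(P(t‑Bu)3)2, KF, THF, rt) gives 17.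

**Further compounds**
F1 | step 5 | methyl 2‑[3,5‑bis(TBSO)phenyl]acetate | COC(=O)Cc1cc(O[Si](C)(C)C(C)(C)C)cc(O[Si](C)(C)C(C)(C)C)c1
F2 | step 5 | methyl 2‑diazo‑2‑[3,5‑bis(TBSO)phenyl]acetate | COC(=O)C(=[N+]=[N-])c1cc(O[Si](C)(C)C(C)(C)C)cc(O[Si](C)(C)C(C)(C)C)c1
F3 | step 5 | methyl (2S)‑2‑(4‑bromo‑2‑formylphenoxy)‑2‑[3,5‑bis(TBSO)phenyl]acetate | COC(=O)[C@@H](Oc1ccc(Br)cc1C=O)c1cc(O[Si](C)(C)C(C)(C)C)cc(O[Si](C)(C)C(C)(C)C)c1
F4 | step 5 | methyl (2S)‑2‑[4‑bromo‑2‑(formyloxy)phenoxy]‑2‑[3,5‑bis(TBSO)phenyl]acetate | COC(=O)[C@@H](Oc1ccc(Br)cc1OC=O)c1cc(O[Si](C)(C)C(C)(C)C)cc(O[Si](C)(C)C(C)(C)C)c1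
F5 | step 5 | methyl (2S)‑2‑(4‑bromo‑2‑hydroxyphenoxy)‑2‑[3,5‑bis(TBSO)phenyl]acetate | COC(=O)[C@@H](Oc1ccc(Br)cc1O)c1cc(O[Si](C)(C)C(C)(C)C)cc(O[Si](C)(C)C(C)(C)C)c1
F6 | step 6 | (1S,2S)‑2‑(4‑bromo‑2‑hydroxyphenoxy)‑1‑[3,4‑bis(TBSO)phenyl]‑2‑[3,5‑bis(TBSO)phenyl]ethan‑1‑ol | O[C@@H](c1ccc(O[Si](C)(C)C(C)(C)C)c(O[Si](C)(C)C(C)(C)C)c1)[C@H](c1cc(O[Si](C)(C)C(C)(C)C)cc(O[Si](C)(C)C(C)(C)C)c1)Oc1ccc(Br)cc1O
F7 | step 9 | 2‑[(E)‑2‑[3,5‑bis(TBSO)phenyl]ethenyl]‑4,4,5,5‑tetramethyl‑1,3,2‑dioxaborolane | CC(C)(C)[Si](C)(C)Oc1cc(/C=C/B2OC(C)(C)C(C)(C)O2)cc(O[Si](C)(C)C(C)(C)C)c1
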